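**Strategy.** Everything rests on installing all four aryl bromines last, on a symmetric dibenzyl ether that is already in place. Each benzene ring is a guaiacol: the free C4 hydroxyl (para to the C1 CH2O arm) sends bromine to C3, its only open ortho carbon, and the C5 methoxyl then sends the second bromine to C2, its para carbon, leaving C6–H untouched. One buffered tetrabromination of bis(4-hydroxy-3-methoxybenzyl) ether thus makes C3–Br and C2–Br on both rings at once. This precursor, two vanillyl units joined through one benzylic oxygen with free phenols, is built from vanillin acetate by silane reductive homo-etherification and deacetylation; chelation-controlled O-demethylation finishes the synthesis.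

Key step: step 3

Remark: ring atoms are numbered C1 (carbon bearing CH2O), C2, C3, C4 (oxygen para to C1), C5 (oxygen meta to C1) and C6 throughout, so the "3-methoxy" carbon in the vanillyl names is C5 here; reagents that deliver only hydrogen or only remove groups stand under Conditions.

Step 1
Reactants: 1 vanillin acetate (4-formyl-2-methoxyphenyl acetate), two molecules
Product: 3 bis(4-acetoxy-3-methoxybenzyl) ether, via 4-acetoxy-3-methoxybenzyl triethylsilyl ether 2 (not isolated)
Conditions: Et3SiH (1.2 equiv per aldehyde), FeCl3 (5 mol %), MeNO2, 0 °C → rt
Reagents that add atoms: none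
Why: Lewis-acid-catalysed reductive etherification: hydrosilylation of one aldehyde gives silyl ether 2, which adds to a second activated aldehyde to form an oxocarbenium ion that Et3SiH reduces to the symmetric ether; the acetylated phenol keeps the ring too electron-poor for Friedel–Crafts benzylation or over-reduction, which is why the ether is made here and not by acid condensation of a free para-hydroxybenzyl alcohol.

Step 2
Reactants: 3 bis(4-acetoxy-3-methoxybenzyl) ether
Product: 4 bis(4-hydroxy-3-methoxybenzyl) ether
Conditions: K2CO3 (0.2 equiv), MeOH, 0 °C; NH4Cl quench
Reagents that add atoms: none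
Why: Base-catalysed transesterification (methanolysis) of the two aryl acetates is fast because phenoxide is a good leaving group, and the cold basic medium with a neutral quench should not ionise the para-hydroxybenzyl ether.

Step 3
Reactants: 4 bis(4-hydroxy-3-methoxybenzyl) ether; 5 bromine (4 equiv)
Product: 7 bis(2,3-dibromo-4-hydroxy-5-methoxybenzyl) ether, via bis(3-bromo-4-hydroxy-5-methoxybenzyl) ether 6 (not isolated)
Conditions: Br2 (2 × 2.05 equiv), NaOAc (6 equiv), AcOH–CH2Cl2, 0 °C → rt, dark; aq. Na2S2O3
Reagents that add atoms: bromine, BrBr
Why: Each ring undergoes two successive electrophilic aromatic brominations through arenium ions: the free C4 hydroxyl activates C3, its only unsubstituted ortho carbon, giving 6, and the C5 methoxyl then directs the second bromine to its para carbon C2 in preference to its ortho carbon C6. The closest known reaction type is the two-stage nuclear bromination of 4-hydroxy-3-methoxyarenes of the vanillin family, first ortho to hydroxyl and then para to methoxyl. No ring is closed and no stereocentre is formed. The step needs site selectivity for C3 and C2 over C6, which the hydroxyl-ortho and methoxyl-para preferences should secure, and chemoselectivity against ipso attack at C1, which would expel or oxidise the benzylic arm. The latter should be helped by un-ionised phenols in acetic acid, low temperature, darkness, the absence of a Lewis acid, and the arm being an ether and not a free benzylic alcohol. NaOAc converts the four equivalents of HBr into NaBr so that the acid-labile ether is not cleaved, and each bromine makes the ring poorer and the ether harder to ionise.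

Step 4
Reactants: 7 bis(2,3-dibromo-4-hydroxy-5-methoxybenzyl) ether
Product: 8 bis(2,3-dibromo-4,5-dihydroxybenzyl) ether
Conditions: AlCl3 (2.4 equiv), pyridine (10 equiv), CH2Cl2, 40 °C; cold 1 M HCl, EtOAc (no alcoholic solvents)
Reagents that add atoms: none
Why: Chelation-assisted Lewis-acid O-demethylation of an ortho-hydroxyanisole: each C4 phenol binds aluminium, the metal coordinates the neighbouring C5 methoxyl oxygen in a five-membered chelate, and pyridine removes the activated methyl group by SN2 attack; the benzylic ether oxygen has no chelating neighbour and all AlCl3 is held as its pyridine complex, so the ether on the electron-poor dibromo rings should survive.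

**Compound list**

1 | vanillin acetate (4-formyl-2-methoxyphenyl acetate) | COc1cc(C=O)ccc1OC(C)=O | starting material
2 | 4-acetoxy-3-methoxybenzyl triethylsilyl ether | CC[Si](CC)(CC)OCc1ccc(OC(C)=O)c(OC)c1 | intermediate
3 | bis(4-acetoxy-3-methoxybenzyl) ether | CC(=O)Oc1ccc(COCc2ccc(OC(C)=O)c(OC)c2)cc1OC | intermediate
4 | bis(4-hydroxy-3-methoxybenzyl) ether | COc1cc(COCc2ccc(O)c(OC)c2)ccc1O | intermediate
5 | bromine | BrBr | starting material
6 | bis(3-bromo-4-hydroxy-5-methoxybenzyl) ether | COc1cc(COCc2cc(OC)c(O)c(Br)c2)cc(Br)c1O | intermediate
7 | bis(2,3-dibromo-4-hydroxy-5-methoxybenzyl) ether | COc1cc(COCc2cc(OC)c(O)c(Br)c2Br)c(Br)c(Br)c1O | intermediate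
8 | bis(2,3-dibromo-4,5-dihydroxybenzyl) ether | Oc1cc(COCc2cc(O)c(O)c(Br)c2Br)c(Br)c(Br)c1O | target

Total step count: 4
Longest linear sequence: 4 steps (1 → 3 → 4 → 7 → 8)

**Steps most likely to fail**

1. Step 3 (key step). What may go wrong: ipso attack of bromine at C1 with expulsion or oxidation of the benzylic arm, acidolysis of the ether by HBr or acetic acid, or incomplete bromination at C2. Fallback, setting out from 1 and rejoining the route at 7: the bromines are placed on the aldehyde before the ether exists, where C1 carries a formyl group that cannot leave. Methanolysis of 1 (K2CO3, MeOH) gives vanillin F1. Br2 in MeOH at 0 °C then gives 3-bromo-4-hydroxy-5-methoxybenzaldehyde F2. Br2 with NaOAc and iron powder in AcOH gives 2,3-dibromo-4-hydroxy-5-methoxybenzaldehyde F3. NaBH4 in THF/EtOH gives 2,3-dibromo-4-hydroxy-5-methoxybenzyl alcohol F4. Dehydrative self-etherification of F4 (cat. TsOH, CH2Cl2, 4 Å sieves) should then give 7, because the deactivated ring, with only C6–H left, leaves the benzylic hydroxyl as the only good nucleophile for the para-hydroxybenzyl cation.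

2. Step 4. What may go wrong: ionisation of the benzylic C–O bond once the para oxygen is bound to aluminium, with capture by chloride or pyridine; solvolysis of the product ether during acidic work-up; or stalling after one demethylation. Fallback, setting out from 7 and rejoining at 8: the ether cleavage is accepted and the ether is rebuilt at the end. Excess BBr3 (CH2Cl2, −78 °C → rt) removes both methyl groups and opens the ether to 2,3-dibromo-4,5-dihydroxybenzyl bromide F5. Hydrolysis in aqueous acetone gives 2,3-dibromo-4,5-dihydroxybenzyl alcohol F6. Dehydrative self-condensation of F6 (cat. TsOH, MeCN, 4 Å sieves, rt) should give 8, since this para-hydroxybenzyl alcohol ionises readily and its aliphatic hydroxyl is the most nucleophilic partner.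

3. Step 1. What may go wrong: over-reduction of the benzylic carbon to a methyl group, stalling at the silyl ether stage, or Lewis-acid loss of the acetate. Fallback, setting out from 1 and rejoining at 3: the ether is made by a neutral two-component alkylation. NaBH4 reduction of 1 (THF–H2O, 0 °C, short contact) gives 4-acetoxy-3-methoxybenzyl alcohol F7. Half of it is converted with PBr3 (CH2Cl2, 0 °C) into 4-acetoxy-3-methoxybenzyl bromide F8. F7 and F8 are then joined by Ag2O-promoted Williamson-type etherification (CH2Cl2, 4 Å sieves, dark), which should give 3 without touching the aryl acetates.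

**Further compounds**

F1 | step 3 | vanillin (4-hydroxy-3-methoxybenzaldehyde) | COc1cc(C=O)ccc1O
F2 | step 3 | 3-bromo-4-hydroxy-5-methoxybenzaldehyde | COc1cc(C=O)cc(Br)c1O
F3 | step 3 | 2,3-dibromo-4-hydroxy-5-methoxybenzaldehyde | COc1cc(C=O)c(Br)c(Br)c1O
F4 | step 3 | 2,3-dibromo-4-hydroxy-5-methoxybenzyl alcohol | COc1cc(CO)c(Br)c(Br)c1O
F5 | step 4 | 2,3-dibromo-4,5-dihydroxybenzyl bromide | Oc1cc(CBr)c(Br)c(Br)c1O
F6 | step 4 | 2,3-dibromo-4,5-dihydroxybenzyl alcohol | Oc1cc(CO)c(Br)c(Br)c1O
F7 | step 1 | 4-acetoxy-3-methoxybenzyl alcohol | COc1cc(CO)ccc1OC(C)=O
F8 | step 1 | 4-acetoxy-3-methoxybenzyl bromide | COc1cc(CBr)ccc1OC(C)=O
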